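## Structural features

- The molecule is two six-membered carbocycles joined through one methylene carbon. Ring A is a dearomatised acylphloroglucinol, written here with locants A1 to A6: A1 is the quaternary carbon, A2 and A6 are enolic C–OH carbons, A3 carries the bridge, A4 is the ring ketone and A5 carries an isobutyryl group. Ring B is a benzene ring (C4a to C8a) fused to a 2,2-dimethyl-2H-pyran (O1, C2 to C4), with hydroxyls on C5 and C7, an isobutyryl group on C6 and the bridge on C8.
- The only stereocentre is A1 (methyl and prenyl), which is (R) in the enol tautomer of the SMILES. It has no stereogenic neighbour and no acidic hydrogen, so it cannot epimerise, but it also cannot be corrected once set.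
- The two ring neighbours of A1 (A2 and A6) differ only one atom further out, so the two faces of any flat precursor are hard to tell apart.
- Fragile groups are the prenyl alkene and the C3=C4 alkene (acid closes them onto a neighbouring enol or phenol OH, and hydrogenation is excluded), the β-triketone (retro-Claisen cleavage by hard nucleophiles), the doubly activated methylene bridge (transfer between phloroglucinol units on heating with acid or base) and the electron-rich phenols (oxidation).
- The real difficulties are three: the hexasubstituted ring B with five different substituents in a fixed order, an unsymmetrical bridge without homodimers, and enantiocontrol at A1.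
- The key step uses the fact that O1 and C4 sit on the neighbouring carbons C8a and C4a, directly beside the C5 oxygen. If C8a≡C4a is an aryne bond flanked by the C5 ether, the carbonyl group of a five-carbon enal can deliver both atoms in one orientation and bring C2, C3 and C4 of the pyran with it.

## Logic of the disconnections

**24 ⇒ 17 + 22.** The bond between the bridge carbon and A3 is cut. This divides the molecule into halves of similar size, keeps the stereocentre in one half, and exposes the prenyl/enol pair only to a neutral, warm final step. The bridge carbon is attached to ring B alone before the union, so no statistical methylene condensation is needed. The forward step demands that 17 release the electrophile 23 below the temperature at which methylene transfer sets in, and that 22 react through carbon A3.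

**17 ⇒ 16.** The C8–CH2 bond is cut. C8 is the last free position of ring B and lies ortho to the C7 hydroxyl. The gain is a return to a simple acylchromene. The demand is clean mono-aminomethylation at carbon.

**16 ⇒ 15 ⇒ 12 + 13.** The two acetal O–C bonds are restored and the C6–C(acyl) bond is cut. In 12, C6 is the one position flanked by two chelating acetal ethers, which is the reason for cutting there. The gain is a benzene ring with no carbon substituent other than the pyran. The demands are metalation at C6 and not at C8, a single acyl transfer, and acid deprotection at a stage where no prenyl group is present.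

**12 ⇒ 7 + 8 (key).** O1–C2, C4a–C4 and C8a–O1 are cut; in the forward sense the C=O bond of 8 is given up. One ring and three bonds fall away, every pyran carbon comes from commercial 8, and the aromatic part shrinks to a 1,2,3,5-tetrasubstituted benzene. The demands are regioselective capture of aryne 9 and a ring closure of 11 that outruns intermolecular traps.

**7 ⇒ 4 ⇒ 3 ⇒ 2 ⇒ 1.** The O–S bond of the triflate, the C–Si bond (formed forward by O→C silyl shift through 5 and 6), the C–Br bond and two acetal O–C bonds are cut. Silicon and the leaving group must be neighbours with silicon beside an ether, and a bromine ortho to the free hydroxyl of 2 encodes exactly this. The gain is the symmetric triol 1. The demands are ortho-selective monobromination and acceptance of a statistical bis-protection on the cheapest material of the route.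

**22 ⇒ 20 + 21.** The A1–CH2(prenyl) bond is cut. This leaves an achiral aromatic precursor and creates the stereocentre in the same step that dearomatises the ring. The gain is a two-step access to ring A. The demands are reaction at the methyl-bearing carbon, attack at the unsubstituted allyl terminus, mono-alkylation, and facial control by the chiral ligand.

**20 ⇒ 18 + 19.** The aryl–C(acyl) bond is cut. The two free ring positions of 18 are equivalent, so only one ketone can form; the demand is mono-acylation.

## Other disconnections considered

**Alternative 1:** The cut is the A5–A6 bond of ring A.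
- Forward step: Mg(OMe)2 in methanol opens the lactone of A1, (3R)-3-methyl-3-(3-methylbut-2-en-1-yl)-6-(3-methyl-2-oxobutyl)-2H-pyran-2,4(3H)-dione. The magnesium-bound carbanion between the two side-chain ketones then closes onto the new ester (Claisen condensation) to give the ring A acid A2, which is identical with 22.
- In its favour: the stereocentre exists as an sp3 quaternary carbon between a lactone and a ketone before the ring is made. Its configuration is therefore defined by the substrate and can be checked early. There is no C- versus O-alkylation or mono- versus bis-alkylation problem on an ambident phenoxide, and magnesium chelation pre-organises the six-membered closure.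
- Against it here: A1 needs its own multi-step assembly, including an enantioselective construction of the same quaternary carbon. Methoxide can also attack the ketone next to the quaternary carbon (retro-Claisen cleavage) in competition with lactone opening.
- Comparison: this alternative replaces only steps 9 and 10 of the chosen plan; it says nothing about ring B or the bridge and does not compete with the aryne annulation. On stereochemical security it is the better of the two. On mechanism both end in the same vinylogous acid. On step economy the chosen two-step dearomatisation is shorter. It is the natural replacement if step 10 cannot be made selective.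

**Alternative 2:** The cuts are three C–C bonds of the benzene ring (C4a–C8a, C5–C6, C8–C8a) and O1–C2.
- Forward step: heating A3, 3-ethoxycyclobut-2-en-1-one, with A4, triisopropyl{[(3Z)-5-methylhexa-3,5-dien-1-yn-1-yl]oxy}silane, starts a cascade. Four-electron opening, [2+2] addition, a second opening and 6π closure build the benzene ring; a hydrogen shift and oxa-6π closure then form the pyran. The product is A5, 7-ethoxy-2,2-dimethyl-5-(triisopropylsilyloxy)-2H-chromene.
- In its favour: the benzene ring is made from scratch under neutral thermal conditions, without fluoride or organolithium. The regiochemistry is written into the polarity of the ynol ether and does not depend on an inductive bias, which is a point where it is the better plan. It forms four ring bonds where the aryne route forms three. The C5 and C7 oxygens emerge differentiated (silyl against ethyl), a better handle for directing an acyl group to C6 than two identical acetal ethers.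
- Against it here: the C7 ethyl ether must be cleaved late, and ether cleavage with BBr3 or a thiolate is at odds with the chromene alkene and the acyl group. A4 is a sensitive reagent that takes several steps and needs a defined Z-alkene, and A3 is costly. A5 still has both C6 and C8 unsubstituted, so the downstream work is not reduced.
- Comparison: on structure the two key products are equals (same free positions). On mechanism both finish with the same oxa-6π closure. On step economy the chosen precursor 7 is reached in four routine steps from a cheap triol and its acetals come off in dilute acid, so the chosen plan is shorter and ends more gently.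

**Alternative 3:** The cut is the A2–A3 bond of ring A, with the bridge and protected ring B already attached.
- Forward step: excess LiN(iPr)2 deprotonates the methylene next to the A4 ketone of A6, methyl (2S)-7-[5,7-bis(methoxymethoxy)-2,2-dimethyl-6-(2-methylpropanoyl)-2H-chromen-8-yl]-2-methyl-2-(3-methylbut-2-en-1-yl)-4-(2-methylpropanoyl)-3,5-dioxoheptanoate. Dieckmann closure onto the ester gives A7, the bis(methoxymethyl) ether of 24, and acid then frees the phenols.
- In its favour: the bridge is an ordinary carbon of an arylpropanoyl chain, so homodimers and methylene transfer are impossible; on this point it is the better plan. The stereocentre is carried in from a defined building block, which makes it the equal of Alternative 1 in stereochemical security.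
- Against it here: the sequence is long and linear. A6 has several acidic sites, so the closure has to be steered through a polyanion and competes with retro-Claisen cleavage at the quaternary carbon. The C8 side chain of ring B must be introduced at the position that acetal-directed metalation does not favour. The final acid treatment of A7 meets the prenyl group next to enolic hydroxyls, which invites cyclisation to a pyran.
- Comparison: the chosen plan removes the acetals before the prenyl group enters and joins two finished halves under neutral conditions. It is shorter and more convergent, but it pays with a bridge-forming step that needs control.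

Key step: step 5

Remarks and assumptions on the chemistry:
- Structure check: the aryne carbon remote from the flanking acetal ether becomes C8a and the one beside it C4a, so the two ethers end on C5 and C7. Compounds 7, 8 and 12 are consistent with ring B of the target and need no correction.
- Design choices for reliability: amine-mediated ortho-bromination fixes the silicon/triflate placement in 7; a Weinreb amide gives single acyl transfer in step 6; a preformed Mannich base replaces free formaldehyde for the bridge.
- Assumption: all ring A compounds are written as the enol tautomers of their SMILES, and the descriptor (R) refers to that tautomer. The priority order at A1 is: C–OH carbon next to the acyl-bearing carbon, then the other C–OH carbon, then prenyl CH2, then CH3.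
- Assumption: the sense of induction of the chiral diphosphine in step 10 cannot be predicted with certainty for this nucleophile. The ligand is defined as the enantiomer that gives 22.

## Route

Step 1
Reactants: 1 phloroglucinol (benzene-1,3,5-triol)
Product: 2 3,5-bis(methoxymethoxy)phenol
Conditions: MOMCl (2.1 equiv), i-Pr2NEt (2.3 equiv), DMF, 0 °C → rt
Reagents that add atoms: chloromethyl methyl ether, COCCl
Why: O-alkylation of the phenoxide by a hard chloromethyl ether (acetal protection) with no C-alkylation expected. The step is statistical, so 2 is separated from the mono- and tris-ethers, which can be recycled.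

Step 2
Reactants: 2 3,5-bis(methoxymethoxy)phenol
Product: 3 2-bromo-3,5-bis(methoxymethoxy)phenol
Conditions: NBS (1.0 equiv), i-Pr2NH (10 mol %), CH2Cl2, −78 → −40 °C
Reagents that add atoms: N-bromosuccinimide, O=C1CCC(=O)N1Br
Why: Amine-mediated electrophilic bromination, in which the N-bromoamine is delivered through a hydrogen bond to the phenol OH and so attacks an ortho position. Both ortho positions are equivalent, the position between the two acetal ethers is shielded by both chains, and one equivalent at low temperature should limit dibromination.

Step 3
Reactants: 3 2-bromo-3,5-bis(methoxymethoxy)phenol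
Product: 4 [2-bromo-3,5-bis(methoxymethoxy)phenoxy]trimethylsilane
Conditions: (Me3Si)2NH, THF, 65 °C; concentrate, use crude
Reagents that add atoms: hexamethyldisilazane, C[Si](C)(C)N[Si](C)(C)C
Why: O-silylation of a phenol by hexamethyldisilazane, which forms no salt and places silicon on the oxygen next to the bromine for the migration of step 4.

Step 4
Reactants: 4 [2-bromo-3,5-bis(methoxymethoxy)phenoxy]trimethylsilane
Product: 7 3,5-bis(methoxymethoxy)-2-(trimethylsilyl)phenyl trifluoromethanesulfonate, via aryllithium 5 (not isolated), via lithium phenoxide 6 (not isolated)
Conditions: n-BuLi (1.1 equiv), THF, −78 °C; then Tf2O (1.2 equiv), −78 °C → 0 °C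
Reagents that add atoms: trifluoromethanesulfonic anhydride, O=S(=O)(OS(=O)(=O)C(F)(F)F)C(F)(F)F
Why: Bromine–lithium exchange is much faster at −78 °C than acetal-directed deprotonation, and the ortho-lithiated silyl ether 5 undergoes the anionic 1,3-shift of silicon from oxygen to carbon (retro-Brook rearrangement) to give 6. The phenoxide is then sulfonylated in the same flask, which is the standard entry to ortho-silylaryl triflates.

Step 5
Reactants: 7 3,5-bis(methoxymethoxy)-2-(trimethylsilyl)phenyl trifluoromethanesulfonate; 8 3-methylbut-2-enal
Product: 12 5,7-bis(methoxymethoxy)-2,2-dimethyl-2H-chromene, via aryne 9 (not isolated), via benzoxete 10 (not isolated), via ortho-quinone methide 11 (not isolated)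
Conditions: CsF (3 equiv), 8 (4 equiv), MeCN, 40 °C, 7 added over 4 h
Reagents that add atoms: none
Why: Fluoride attack on silicon with loss of triflate should release aryne 9 slowly into an excess of 8. The carbonyl oxygen of 8, made more nucleophilic by its vinylogous dimethyl donor, adds to the aryne carbon remote from the flanking methoxymethyl ether, because that carbon is the more electrophilic end of the distorted triple bond and the aryl anion then develops beside the inductively stabilising C–O bond; collapse of the zwitterion onto the carbonyl carbon gives benzoxete 10 (formal [2+2], forming C8a–O1 and C4a–C4). Conrotatory four-electron opening of 10 cleaves the former carbonyl C–O bond and gives ortho-quinone methide 11, whose 1-oxatriene closes by disrotatory oxa-6π electrocyclisation (O1–C2) with recovery of aromaticity; this pericyclic closure is the only lasting ring-forming event and gives the six-membered pyran, while the E isomer of 11 can return through 10. No stereocentre is created because C2 carries two methyl groups. The closest known reaction types are the [2+2] capture of arynes by formamides and aldehydes with benzoxete opening, and the electrocyclisation of enal-derived ortho-quinone methides to 2H-chromenes. The step needs regioselective aryne capture, secured by the single ether beside the triple bond (the second ether is too remote to compete), and it needs closure of 11 to outrun capture by a second aryne or aldehyde, secured by the intramolecular 6π closure, the excess of 8 and the slow release of 9.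

Step 6
Reactants: 12 5,7-bis(methoxymethoxy)-2,2-dimethyl-2H-chromene; 13 N-methoxy-N,2-dimethylpropanamide
Product: 15 1-[5,7-bis(methoxymethoxy)-2,2-dimethyl-2H-chromen-6-yl]-2-methylpropan-1-one, via 6-lithiochromene 14 (not isolated)
Conditions: n-BuLi (1.2 equiv), THF, 0 °C, 1 h; then 13 (1.5 equiv), −78 °C → rt; then H2O
Reagents that add atoms: none
Why: Directed ortho-metalation, in which C6–H lies between two chelating acetal ethers that cooperate, whereas C8–H has only one such neighbour and the poorly coordinating tertiary-alkyl pyran oxygen. Aryllithium 14 adds once to the Weinreb amide, and the chelated tetrahedral adduct releases the ketone only on work-up.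

Step 7
Reactants: 15 1-[5,7-bis(methoxymethoxy)-2,2-dimethyl-2H-chromen-6-yl]-2-methylpropan-1-one
Product: 16 1-(5,7-dihydroxy-2,2-dimethyl-2H-chromen-6-yl)-2-methylpropan-1-one
Conditions: 3 M aq. HCl, MeOH, 40 °C
Reagents that add atoms: none
Why: Acid-catalysed acetal exchange with methanol frees both phenols, which are stabilised by hydrogen bonding to the C6 ketone. The 2,2-dimethylchromene should tolerate dilute acid at this temperature, and the step is placed before the union so that the prenyl group never meets acid.

Step 8
Reactants: 16 1-(5,7-dihydroxy-2,2-dimethyl-2H-chromen-6-yl)-2-methylpropan-1-one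
Product: 17 1-{8-[(dimethylamino)methyl]-5,7-dihydroxy-2,2-dimethyl-2H-chromen-6-yl}-2-methylpropan-1-one
Conditions: Me2N=CH2+ I− (1.1 equiv), Et3N (1.1 equiv), CH2Cl2, 0 °C → rt
Reagents that add atoms: N,N-dimethylmethyleneiminium iodide (Eschenmoser's salt), C=[N+](C)C.[I-]
Why: Mannich aminomethylation of a phenoxide with a preformed iminium salt, where C8 is the only unsubstituted ring carbon and lies ortho to the C7 oxygen. With no free formaldehyde present the reaction should stop at the mono-adduct, a stable zwitterionic Mannich base.

Step 9
Reactants: 18 2-methylbenzene-1,3,5-triol; 19 2-methylpropanoyl chloride (isobutyryl chloride)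
Product: 20 2-methyl-1-(2,4,6-trihydroxy-3-methylphenyl)propan-1-one
Conditions: AlCl3 (3.5 equiv), PhNO2/CH2Cl2, 0 °C → 45 °C; aq. HCl
Reagents that add atoms: none
Why: Friedel–Crafts C-acylation of a highly activated arene whose two free positions are equivalent, so only one ketone can form. The chelated acylphloroglucinol is deactivated towards a second acylation.

Step 10
Reactants: 20 2-methyl-1-(2,4,6-trihydroxy-3-methylphenyl)propan-1-one; 21 3-methylbut-2-en-1-yl acetate (prenyl acetate)
Product: 22 (4R)-3,5-dihydroxy-4-methyl-4-(3-methylbut-2-en-1-yl)-2-(2-methylpropanoyl)cyclohexa-2,5-dien-1-one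
Conditions: Pd2(dba)3·CHCl3 (2.5 mol %), DACH-phenyl Trost ligand [trans-N,N'-bis(2-diphenylphosphinobenzoyl)cyclohexane-1,2-diamine] (7.5 mol %, enantiomer as required for 22), Et3N (1.1 equiv), 20 (1.2 equiv), CH2Cl2, 0 °C → rt; aq. HCl
Reagents that add atoms: none
Why: Tsuji–Trost asymmetric allylic alkylation with dearomatisation, in which zerovalent palladium ionises 21 to the π-prenyl complex and the phenoxide of 20 attacks its unsubstituted terminus through the methyl-bearing ring carbon, the most electron-rich site; the resulting vinylogous acid is held as its less nucleophilic ammonium salt. The chiral pocket of the C2-symmetric diphosphine distinguishes the acyl-flanked from the hydrogen-flanked side of the flat nucleophile and so sets the quaternary centre A1, while any O-prenyl ether re-ionises and is funnelled to the C-alkylated product.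

Step 11
Reactants: 17 1-{8-[(dimethylamino)methyl]-5,7-dihydroxy-2,2-dimethyl-2H-chromen-6-yl}-2-methylpropan-1-one; 22 (4R)-3,5-dihydroxy-4-methyl-4-(3-methylbut-2-en-1-yl)-2-(2-methylpropanoyl)cyclohexa-2,5-dien-1-one
Product: 24 (4R)-6-{[5,7-dihydroxy-2,2-dimethyl-6-(2-methylpropanoyl)-2H-chromen-8-yl]methyl}-3,5-dihydroxy-4-methyl-4-(3-methylbut-2-en-1-yl)-2-(2-methylpropanoyl)cyclohexa-2,5-dien-1-one, via ortho-quinone methide 23 (not isolated)
Conditions: 1,4-dioxane, 80 °C, N2 stream; then 1 M aq. HCl wash
Reagents that add atoms: none
Why: Thermal loss of dimethylamine from the zwitterionic Mannich base gives quinone methide 23, and the enolate of 22 adds through carbon A3 (Michael addition) with re-aromatisation of ring B as the driving force; O-alkylation is reversible under these conditions. The quaternary centre of 22 has no acidic hydrogen and takes no part, so its configuration should pass unchanged into 24.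

## Compound list

1 | phloroglucinol (benzene-1,3,5-triol) | Oc1cc(O)cc(O)c1 | starting material
2 | 3,5-bis(methoxymethoxy)phenol | COCOc1cc(O)cc(OCOC)c1 | intermediate
3 | 2-bromo-3,5-bis(methoxymethoxy)phenol | COCOc1cc(OCOC)c(Br)c(O)c1 | intermediate
4 | [2-bromo-3,5-bis(methoxymethoxy)phenoxy]trimethylsilane | COCOc1cc(OCOC)c(Br)c(O[Si](C)(C)C)c1 | intermediate
5 | [2,4-bis(methoxymethoxy)-6-(trimethylsilyloxy)phenyl]lithium (transient) | COCOc1cc(OCOC)c([Li])c(O[Si](C)(C)C)c1 | intermediate
6 | lithium 3,5-bis(methoxymethoxy)-2-(trimethylsilyl)phenoxide (transient) | COCOc1cc(OCOC)c([Si](C)(C)C)c([O-])c1.[Li+] | intermediate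
7 | 3,5-bis(methoxymethoxy)-2-(trimethylsilyl)phenyl trifluoromethanesulfonate | COCOc1cc(OCOC)c([Si](C)(C)C)c(OS(=O)(=O)C(F)(F)F)c1 | intermediate
8 | 3-methylbut-2-enal | CC(C)=CC=O | starting material
9 | 3,5-bis(methoxymethoxy)benzyne (1,2-didehydro-3,5-bis(methoxymethoxy)benzene, transient) | COCOC1=CC(OCOC)=CC#C1 | intermediate
10 | 3,5-bis(methoxymethoxy)-2-(2-methylprop-1-en-1-yl)-2H-1-benzoxete (racemic, transient) | COCOc1cc(OCOC)c2C(C=C(C)C)Oc2c1 | intermediate
11 | (6Z)-3,5-bis(methoxymethoxy)-6-(3-methylbut-2-en-1-ylidene)cyclohexa-2,4-dien-1-one (transient) | O=C1C=C(OCOC)C=C(OCOC)/C1=C/C=C(C)C | intermediate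
12 | 5,7-bis(methoxymethoxy)-2,2-dimethyl-2H-chromene | COCOc1cc(OCOC)c2C=CC(C)(C)Oc2c1 | intermediate
13 | N-methoxy-N,2-dimethylpropanamide | CC(C)C(=O)N(C)OC | starting material
14 | [5,7-bis(methoxymethoxy)-2,2-dimethyl-2H-chromen-6-yl]lithium (transient) | COCOc1cc2OC(C)(C)C=Cc2c(OCOC)c1[Li] | intermediate
15 | 1-[5,7-bis(methoxymethoxy)-2,2-dimethyl-2H-chromen-6-yl]-2-methylpropan-1-one | CC(C)C(=O)c1c(OCOC)cc2OC(C)(C)C=Cc2c1OCOC | intermediate
16 | 1-(5,7-dihydroxy-2,2-dimethyl-2H-chromen-6-yl)-2-methylpropan-1-one | CC(C)C(=O)c1c(O)cc2OC(C)(C)C=Cc2c1O | intermediate
17 | 1-{8-[(dimethylamino)methyl]-5,7-dihydroxy-2,2-dimethyl-2H-chromen-6-yl}-2-methylpropan-1-one | CC(C)C(=O)c1c(O)c(CN(C)C)c2OC(C)(C)C=Cc2c1O | intermediate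
18 | 2-methylbenzene-1,3,5-triol | Cc1c(O)cc(O)cc1O | starting material
19 | 2-methylpropanoyl chloride (isobutyryl chloride) | CC(C)C(Cl)=O | starting material
20 | 2-methyl-1-(2,4,6-trihydroxy-3-methylphenyl)propan-1-one | CC(C)C(=O)c1c(O)cc(O)c(C)c1O | intermediate
21 | 3-methylbut-2-en-1-yl acetate (prenyl acetate) | CC(C)=CCOC(C)=O | starting material
22 | (4R)-3,5-dihydroxy-4-methyl-4-(3-methylbut-2-en-1-yl)-2-(2-methylpropanoyl)cyclohexa-2,5-dien-1-one | CC(C)=CC[C@]1(C)C(O)=CC(=O)C(C(=O)C(C)C)=C1O | intermediate
23 | 5-hydroxy-2,2-dimethyl-8-methylidene-6-(2-methylpropanoyl)-2H-chromen-7(8H)-one (transient) | C=C1C(=O)C(C(=O)C(C)C)=C(O)C2=C1OC(C)(C)C=C2 | intermediate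
24 | (4R)-6-{[5,7-dihydroxy-2,2-dimethyl-6-(2-methylpropanoyl)-2H-chromen-8-yl]methyl}-3,5-dihydroxy-4-methyl-4-(3-methylbut-2-en-1-yl)-2-(2-methylpropanoyl)cyclohexa-2,5-dien-1-one | CC(C)=CC[C@]1(C)C(O)=C(Cc2c(O)c(C(=O)C(C)C)c(O)c3c2OC(C)(C)C=C3)C(=O)C(C(=O)C(C)C)=C1O | target

## Step count and least certain steps

Total step count: 11 (steps 1 to 8 for ring B, steps 9 and 10 for ring A, step 11 for the union).
Longest linear sequence: 9 steps (1 → 24 through steps 1 to 8 and 11).

**Step 5 (key step).**
- What may go wrong: the aldehyde oxygen is only a moderate nucleophile. The short-lived aryne may instead be consumed by an ene reaction with the allylic C–H bonds of 8 or by fluoride-induced self-condensation of the enolisable enal. The ortho-quinone methide may be intercepted by a second aryne, and some regiocontrol in the capture may be lost.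
- Fallback: it sets out from 2 and returns at 12. Compound 2 is O-alkylated with 3-chloro-3-methylbut-1-yne (K2CO3, KI, acetone, reflux) to 1,3-bis(methoxymethoxy)-5-[(2-methylbut-3-yn-2-yl)oxy]benzene F1. Heating F1 in N,N-diethylaniline at 180 °C should bring about aryl propargyl ether Claisen rearrangement, 1,5-hydrogen shift and oxa-6π closure to 12. Both positions ortho to the ether oxygen of F1 are equivalent, so only one chromene can arise.

**Step 10.**
- What may go wrong: poor facial selectivity, because the two flanks of the flat phenoxide differ only remotely. Alkylation may also occur at the unsubstituted ring carbon or twice, and the enantiomeric purity may erode through reversible de-allylation of the doubly activated product by zerovalent palladium.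
- Fallback: it sets out from 20 and returns at 22. Base-mediated dearomative prenylation (NaOMe, prenyl bromide, MeOH, 0 °C) gives racemic 3,5-dihydroxy-4-methyl-4-(3-methylbut-2-en-1-yl)-2-(2-methylpropanoyl)cyclohexa-2,5-dien-1-one F2. The enantiomers are separated by preparative chromatography on an amylose tris(3,5-dimethylphenylcarbamate) phase. The (R)-antipode, identified by comparing its circular dichroism curve with the computed one, is 22.

**Step 11.**
- What may go wrong: amine loss from 17 may be sluggish, because the C7 hydroxyl is tied up in a hydrogen bond to the C6 ketone. Methylene transfer between phloroglucinol units (scrambling to symmetrical dimers), or cyclisation of the prenyl group, may then set in at the temperature required.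
- Fallback: a reversal of polarity that sets out from 22 and returns at 24, with 16 as partner. Compound 22 is aminomethylated at A3 (Me2N=CH2+ I−, CH2Cl2, −20 °C) to the betaine (4R)-6-[(dimethylamino)methyl]-3,5-dihydroxy-4-methyl-4-(3-methylbut-2-en-1-yl)-2-(2-methylpropanoyl)cyclohexa-2,5-dien-1-one F3. Warming F3 with 16 in MeCN (rt → 40 °C) should expel dimethylamine to give the highly electrophilic 2-methylene triketone, which C8 of 16 attacks by conjugate addition.

**Step 6.**
- What may go wrong: incomplete site selectivity of the metalation, since C8 is also flanked by two oxygens and may compete with C6. Proton transfer from the α-branched amide to the hindered aryllithium may also return 12.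
- Fallback: the acyl group is installed while the arene is still symmetric; the sequence sets out from 2 and returns at 15, bypassing 7 and 12. Silylation of 2 (i-Pr3SiCl, imidazole, DMF) gives [3,5-bis(methoxymethoxy)phenoxy]tri(propan-2-yl)silane F4. Metalation at the only position flanked by two acetal ethers and acylation (n-BuLi, THF, 0 °C; then 13) gives 1-[2,6-bis(methoxymethoxy)-4-{[tri(propan-2-yl)silyl]oxy}phenyl]-2-methylpropan-1-one F5. Desilylation (TBAF, THF, 0 °C) gives 1-[4-hydroxy-2,6-bis(methoxymethoxy)phenyl]-2-methylpropan-1-one F6. Condensation of F6 with 8 (ethylenediammonium diacetate (cat.), toluene, reflux; Knoevenagel-type attack, then oxa-6π closure) should give 15, the two ortho positions of F6 being equivalent.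

**Step 2.**
- What may go wrong: bromination para to the hydroxyl (between the acetal ethers) or twice, because all three free positions are activated by three oxygens.
- Fallback: carbamate-directed metalation in place of halogenation; it sets out from 2 and returns at 7. Compound 2 with isopropyl isocyanate (Et3N (cat.), CH2Cl2) gives 3,5-bis(methoxymethoxy)phenyl N-(propan-2-yl)carbamate F7. In-situ N-silylation and ortho-lithiation (Me3SiOTf, TMEDA; n-BuLi, Et2O, −78 °C; then Me3SiCl) give 3,5-bis(methoxymethoxy)-2-(trimethylsilyl)phenyl N-(propan-2-yl)carbamate F8. The carbamate is cleaved with Et2NH and DBU in MeCN at 40 °C to 3,5-bis(methoxymethoxy)-2-(trimethylsilyl)phenol F9, which is not isolated but treated with PhNTf2 in the same flask to give 7.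

## Further compounds

F1 | step 5 | 1,3-bis(methoxymethoxy)-5-[(2-methylbut-3-yn-2-yl)oxy]benzene | COCOc1cc(OCOC)cc(OC(C)(C)C#C)c1
F2 | step 10 | racemic 3,5-dihydroxy-4-methyl-4-(3-methylbut-2-en-1-yl)-2-(2-methylpropanoyl)cyclohexa-2,5-dien-1-one | CC(C)=CCC1(C)C(O)=CC(=O)C(C(=O)C(C)C)=C1O
F3 | step 11 | (4R)-6-[(dimethylamino)methyl]-3,5-dihydroxy-4-methyl-4-(3-methylbut-2-en-1-yl)-2-(2-methylpropanoyl)cyclohexa-2,5-dien-1-one | CC(C)=CC[C@]1(C)C(O)=C(CN(C)C)C(=O)C(C(=O)C(C)C)=C1O
F4 | step 6 | [3,5-bis(methoxymethoxy)phenoxy]tri(propan-2-yl)silane | COCOc1cc(OCOC)cc(O[Si](C(C)C)(C(C)C)C(C)C)c1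
F5 | step 6 | 1-[2,6-bis(methoxymethoxy)-4-{[tri(propan-2-yl)silyl]oxy}phenyl]-2-methylpropan-1-one | CC(C)C(=O)c1c(OCOC)cc(O[Si](C(C)C)(C(C)C)C(C)C)cc1OCOC
F6 | step 6 | 1-[4-hydroxy-2,6-bis(methoxymethoxy)phenyl]-2-methylpropan-1-one | CC(C)C(=O)c1c(OCOC)cc(O)cc1OCOC
F7 | step 2 | 3,5-bis(methoxymethoxy)phenyl N-(propan-2-yl)carbamate | COCOc1cc(OCOC)cc(OC(=O)NC(C)C)c1
F8 | step 2 | 3,5-bis(methoxymethoxy)-2-(trimethylsilyl)phenyl N-(propan-2-yl)carbamate | COCOc1cc(OCOC)c([Si](C)(C)C)c(OC(=O)NC(C)C)c1
F9 | step 2 | 3,5-bis(methoxymethoxy)-2-(trimethylsilyl)phenol | COCOc1cc(OCOC)c([Si](C)(C)C)c(O)c1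
A1 | alternative 1 | (3R)-3-methyl-3-(3-methylbut-2-en-1-yl)-6-(3-methyl-2-oxobutyl)-2H-pyran-2,4(3H)-dione | CC(C)=CC[C@]1(C)C(=O)C=C(CC(=O)C(C)C)OC1=O
A2 | alternative 1 | (4R)-3,5-dihydroxy-4-methyl-4-(3-methylbut-2-en-1-yl)-2-(2-methylpropanoyl)cyclohexa-2,5-dien-1-one (identical with 22) | CC(C)=CC[C@]1(C)C(O)=CC(=O)C(C(=O)C(C)C)=C1O
A3 | alternative 2 | 3-ethoxycyclobut-2-en-1-one | CCOC1=CC(=O)C1
A4 | alternative 2 | triisopropyl{[(3Z)-5-methylhexa-3,5-dien-1-yn-1-yl]oxy}silane | C=C(C)/C=C\C#CO[Si](C(C)C)(C(C)C)C(C)C
A5 | alternative 2 | 7-ethoxy-2,2-dimethyl-5-(triisopropylsilyloxy)-2H-chromene | CCOc1cc(O[Si](C(C)C)(C(C)C)C(C)C)c2C=CC(C)(C)Oc2c1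
A6 | alternative 3 | methyl (2S)-7-[5,7-bis(methoxymethoxy)-2,2-dimethyl-6-(2-methylpropanoyl)-2H-chromen-8-yl]-2-methyl-2-(3-methylbut-2-en-1-yl)-4-(2-methylpropanoyl)-3,5-dioxoheptanoate (C4 configurationally labile) | CC(C)=CC[C@](C(=O)C(C(=O)C(C)C)C(=O)CCc1c(OCOC)c(C(=O)C(C)C)c(OCOC)c2C=CC(C)(C)Oc12)(C)C(=O)OC
A7 | alternative 3 | (4R)-6-{[5,7-bis(methoxymethoxy)-2,2-dimethyl-6-(2-methylpropanoyl)-2H-chromen-8-yl]methyl}-3,5-dihydroxy-4-methyl-4-(3-methylbut-2-en-1-yl)-2-(2-methylpropanoyl)cyclohexa-2,5-dien-1-one | CC(C)=CC[C@]1(C)C(O)=C(Cc2c(OCOC)c(C(=O)C(C)C)c(OCOC)c3c2OC(C)(C)C=C3)C(=O)C(C(=O)C(C)C)=C1O
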